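A direct plan would build ring B as the dihydroresorcinol methyl 6-methyl-2,4-dioxocyclohexane-1-carboxylate A1 by a Michael–Claisen condensation of two simple esters. It would make the acid of ring A from 2,5-dimethylresorcinol A2 by formylation, chlorination, bis-methoxymethyl protection and aldehyde oxidation, giving 3-chloro-4,6-bis(methoxymethoxy)-2,5-dimethylbenzoic acid A3.
The acid chloride of A3 would O-acylate A1 to the enol ester A4, selenenylation and selenoxide elimination would aromatise ring B to the protected depside A5, and acid would remove the two acetals.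
Its weakest steps would be:
- The enol ester formation from A1: a doubly ortho-substituted aroyl chloride must choose O over C and one of two enol oxygens of a 1,3-dione, with acyl migration a standing threat.
- The dehydrogenation of A4 with PhSeCl and H2O2: an oxidant and a base act on a vinylogous anhydride, and the aromatic ring B, which could have been bought, is reached only at the end.
- The formylation, acetal protection, oxidation and deprotection run from A2 to A3 and beyond on ring A: four operations that add one carbon and no skeletal bond.

**Retrosynthetic overview**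
Ring A is a 3-methylorsellinate, a tetraketide ring whose carboxyl carbon is the depside carbonyl. The target is therefore cut at two bonds at once: the acyl C–O4 bond to ring B and the C1–C2 bond of ring A (C1 carries the carbonyl, C2 the methyl group).
Ring B is bought intact as methyl orsellinate. Ring A is closed last from the diketo-dioxinone 7, a masked triketo acid: its acylketene is captured by the free 4-OH of ring B and the chain then folds by aldol condensation.
No protecting group, no change of oxidation state and no late aromatisation remain. Chlorine enters last at C3 of ring A, the only open position of the electron-rich ring.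

Key step: step 4

Assumption: 2,2,6-trimethyl-4H-1,3-dioxin-4-one and methyl orsellinate are taken as commercial; the target is achiral, so the labile stereocentre of 5 and 7 needs no control.

Step 1
Reactants: 1 2,2,6-trimethyl-4H-1,3-dioxin-4-one
Product: 3 6-ethyl-2,2-dimethyl-4H-1,3-dioxin-4-one, via lithium dienolate 2 (not isolated)
Conditions: LiN(i-Pr)2 (1.0 equiv), THF, −78 °C; then MeI (1.1 equiv), DMPU (2 equiv), −78 to −40 °C
Reagents that add atoms: iodomethane, CI
Why: Kinetic deprotonation of the C6 methyl group gives the cross-conjugated lithium dienolate 2, which should alkylate at its exocyclic γ-carbon with a small primary halide in the presence of a dipolar additive (vinylogous enolate γ-alkylation), while the low temperature and the absence of excess base hold back a second methylation.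

Step 2
Reactants: 3 6-ethyl-2,2-dimethyl-4H-1,3-dioxin-4-one
Product: 5 2,2-dimethyl-6-(3-oxobutan-2-yl)-4H-1,3-dioxin-4-one (racemic), via lithium dienolate 4 (not isolated)
Conditions: 3 (2.0 equiv), LiN(SiMe3)2 (2.0 equiv), THF, −78 °C; then AcCl (1.0 equiv), −78 °C; aq NH4Cl (excess 3 recovered)
Reagents that add atoms: acetyl chloride, CC(=O)Cl
Why: γ-C-Acylation of a dioxinone lithium dienolate by an acid chloride (vinylogous Claisen condensation) is the standard entry to keto-dioxinones, the second equivalent of dienolate 4 taking up the acidic proton of 5; the new stereocentre beside the ketone forms racemic, is configurationally labile and becomes an aromatic carbon in step 4.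

Step 3
Reactants: 5 2,2-dimethyl-6-(3-oxobutan-2-yl)-4H-1,3-dioxin-4-one
Product: 7 6-(3,5-dioxohexan-2-yl)-2,2-dimethyl-4H-1,3-dioxin-4-one (racemic; largely enolised), via dilithium dianion 6 (not isolated)
Conditions: LiN(i-Pr)2 (2.2 equiv), THF, −78 °C; then MeC(O)N(OMe)Me (1.2 equiv), −78 to −20 °C; aq NH4Cl
Reagents that add atoms: N-methoxy-N-methylacetamide, CC(=O)N(C)OC
Why: Double deprotonation places the second, more reactive carbanion on the terminal methyl group of the ketone, so dianion 6 should be acylated there (Claisen-type acylation of a keto-dioxinone dianion, Harris–Weiler dianion regiochemistry), and the chelated tetrahedral adduct of the Weinreb amide releases the 1,3-diketone only on work-up, which prevents a second addition.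

Step 4
Reactants: 7 6-(3,5-dioxohexan-2-yl)-2,2-dimethyl-4H-1,3-dioxin-4-one; 8 methyl orsellinate (methyl 2,4-dihydroxy-6-methylbenzoate)
Product: 12 methyl 4-[(2,4-dihydroxy-3,6-dimethylbenzoyl)oxy]-2-hydroxy-6-methylbenzoate, via acylketene 9 (not isolated), via triketo aryl ester 10 (not isolated), via aldol carbinol 11 (not isolated)
Conditions: 8 (2.0 equiv), PhMe (concentrated), 110 °C; cool to rt, Et3N (2 equiv), 4 Å MS; then HCl (4 M in 1,4-dioxane), rt (excess 8 recovered)
Reagents that add atoms: none
Why: Proposed new method: at 110 °C the dioxinone of 7 loses acetone by a retro-hetero-Diels–Alder reaction to give acylketene 9, the unchelated 4-OH of 8 adds across its C=C=O unit to give the aryl 4-methyl-3,5,7-trioxooctanoate 10, and after addition of Et3N the C2 carbanion of 10 (octanoate numbering, between ester and ketone) attacks the C7 methyl ketone to give carbinol 11, which loses water and enolises to ring A. The closest known reaction type is the thermolysis of diketo-dioxinones in the presence of aliphatic alcohols followed by aldol aromatisation to alkyl resorcylates, together with the acetoacetylation of phenols by thermolysed dioxinones; new is that a phenol is the trapping partner, so that the resorcylate ester formed is the depside bond itself. Ring A closes as a six-membered carbocycle by a favoured 6-(enolendo)-exo-trig aldol addition of C2 to the C7 carbonyl, and dehydration to the arene makes the closure irreversible. No stereocentre survives, since the labile centre of 7 and the two formed in 11 all become aromatic carbons. The step needs three selectivities: acylation of O4 and not O2 of 8, secured by the hydrogen bond of the 2-OH to the neighbouring ester carbonyl; capture of 9 by the phenol before its own enol oxygen closes a 2-pyranone, for which 8 is used in excess at high concentration; and aldol closure in preference to Claisen closure (C6 onto C1 with loss of aryloxide), favoured because the methyl ketone C7 is the most electrophilic carbonyl of 10 and because only a weak amine base in an aprotic medium, with no alkoxide, is present. The amine is added only after the thermolysis, since 7 itself would otherwise aromatise with its acetonide still in place.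

Step 5
Reactants: 12 methyl 4-[(2,4-dihydroxy-3,6-dimethylbenzoyl)oxy]-2-hydroxy-6-methylbenzoate
Product: 13 methyl 4-[(3-chloro-4,6-dihydroxy-2,5-dimethylbenzoyl)oxy]-2-hydroxy-6-methylbenzoate (CNP0171762.0)
Conditions: SO2Cl2 (1.0 equiv), Et2O, 0 °C
Reagents that add atoms: sulfuryl chloride, O=S(=O)(Cl)Cl
Why: Electrophilic aromatic chlorination should take the single open position of ring A, which is ortho to one free hydroxyl and para to the other, far faster than the two open positions of ring B, which are activated by one chelated hydroxyl and only weakly by the acyloxy group and are deactivated by the methyl ester, so that one equivalent at 0 °C should stop at monochloride 13.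

**Compound list**

1 | 2,2,6-trimethyl-4H-1,3-dioxin-4-one | CC1=CC(=O)OC(C)(C)O1 | starting material
2 | lithium dienolate of 1 (lithium 2,2-dimethyl-6-methylidene-6H-1,3-dioxin-4-olate, not isolated) | [Li+].C=C1C=C([O-])OC(C)(C)O1 | intermediate
3 | 6-ethyl-2,2-dimethyl-4H-1,3-dioxin-4-one | CCC1=CC(=O)OC(C)(C)O1 | intermediate
4 | lithium dienolate of 3 (lithium 6-ethylidene-2,2-dimethyl-6H-1,3-dioxin-4-olate, double bond geometry not defined, not isolated) | [Li+].CC=C1C=C([O-])OC(C)(C)O1 | intermediate
5 | 2,2-dimethyl-6-(3-oxobutan-2-yl)-4H-1,3-dioxin-4-one (racemic) | CC(=O)C(C)C1=CC(=O)OC(C)(C)O1 | intermediate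
6 | dilithium dianion of 5 (one resonance form drawn, not isolated) | [Li+].[Li+].C=C([O-])C(C)=C1C=C([O-])OC(C)(C)O1 | intermediate
7 | 6-(3,5-dioxohexan-2-yl)-2,2-dimethyl-4H-1,3-dioxin-4-one (racemic, keto form drawn) | CC(=O)CC(=O)C(C)C1=CC(=O)OC(C)(C)O1 | intermediate
8 | methyl orsellinate (methyl 2,4-dihydroxy-6-methylbenzoate) | COC(=O)c1c(C)cc(O)cc1O | starting material
9 | 4-methyl-3,5,7-trioxooct-1-en-1-one (acylketene, racemic, not isolated) | CC(=O)CC(=O)C(C)C(=O)C=C=O | intermediate
10 | methyl 2-hydroxy-6-methyl-4-[(4-methyl-3,5,7-trioxooctanoyl)oxy]benzoate (racemic, keto form drawn, not isolated) | COC(=O)c1c(C)cc(OC(=O)CC(=O)C(C)C(=O)CC(C)=O)cc1O | intermediate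
11 | 3-hydroxy-4-(methoxycarbonyl)-5-methylphenyl 2-hydroxy-2,5-dimethyl-4,6-dioxocyclohexane-1-carboxylate (mixture of diastereomers and tautomers, not isolated) | COC(=O)c1c(C)cc(OC(=O)C2C(=O)C(C)C(=O)CC2(C)O)cc1O | intermediate
12 | methyl 4-[(2,4-dihydroxy-3,6-dimethylbenzoyl)oxy]-2-hydroxy-6-methylbenzoate | COC(=O)c1c(C)cc(OC(=O)c2c(C)cc(O)c(C)c2O)cc1O | intermediate
13 | methyl 4-[(3-chloro-4,6-dihydroxy-2,5-dimethylbenzoyl)oxy]-2-hydroxy-6-methylbenzoate | COC(=O)c1c(C)cc(OC(=O)c2c(C)c(Cl)c(O)c(C)c2O)cc1O | target

**Step count**
Total steps: 5. Longest linear sequence: 5 steps (1 → 3 → 5 → 7 → 12 → 13); 8 is bought.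

**Steps most likely to fail**

1. Step 4 (Proposed new method). Three processes could defeat it: internal closure of acylketene 9 to a 2-pyranone could outrun capture by the weakly nucleophilic phenol; aryl ester 10 could expel aryloxide, either by Claisen closure or by base-induced return to the ketene, faster than it undergoes the aldol closure; and the depside could be acylated a second time.

   The fallback closes ring A first with its carboxyl masked and makes the ester bond afterwards by known depside chemistry; it sets out from 7 and returns at 12. Et3N in CH2Cl2 at rt would aromatise 7 with the dioxinone intact (the known diketo-dioxinone aldol aromatisation) to 7-hydroxy-2,2,5,8-tetramethyl-4H-1,3-benzodioxin-4-one F1. BnBr and K2CO3 in DMF would then give 7-(benzyloxy)-2,2,5,8-tetramethyl-4H-1,3-benzodioxin-4-one F2, and KOH in aqueous DMSO at 80 °C would open the acetonide to 4-(benzyloxy)-2-hydroxy-3,6-dimethylbenzoic acid F3. (CF3CO)2O in PhMe at rt would condense F3 through its mixed anhydride with the free 4-OH of 8 to methyl 4-{[4-(benzyloxy)-2-hydroxy-3,6-dimethylbenzoyl]oxy}-2-hydroxy-6-methylbenzoate F4. H2 over Pd/C in EtOAc would finally remove the benzyl group to give 12, before any aryl chloride is present.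

2. Step 5. Chlorination could fail to discriminate between the two phenolic rings, or could run on to a dichloride on ring B once ring A is substituted.

   The fallback introduces the chlorine before ring A exists, so that no choice between rings arises; it sets out from 7 and returns at 13. N-chlorosuccinimide (1.0 equiv) in CH2Cl2 at 0 °C should chlorinate the most enolised carbon, between the two ketones, to give 6-(4-chloro-3,5-dioxohexan-2-yl)-2,2-dimethyl-4H-1,3-dioxin-4-one F5. Thermolysis of F5 with 8 under the conditions of step 4 would pass through 6-chloro-4-methyl-3,5,7-trioxooct-1-en-1-one F6 and methyl 4-[(6-chloro-4-methyl-3,5,7-trioxooctanoyl)oxy]-2-hydroxy-6-methylbenzoate F7. Aldol closure of F7 to 3-hydroxy-4-(methoxycarbonyl)-5-methylphenyl 3-chloro-2-hydroxy-2,5-dimethyl-4,6-dioxocyclohexane-1-carboxylate F8 and dehydration would give 13 directly. The chlorinated carbon cannot lose HCl, because its ring neighbours carry no hydrogen that would allow elimination in place of dehydration.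

3. Step 3. The strongly basic dianion 6 could take a proton from the acetyl group of the Weinreb amide instead of adding to it, or could be acylated on oxygen.

   The fallback makes the same C–C bond at the alcohol oxidation level; it sets out from 5 (through dianion 6) and returns at 7. Acetaldehyde at −78 °C, a fast and non-enolising partner under these conditions, would give the aldol 6-(5-hydroxy-3-oxohexan-2-yl)-2,2-dimethyl-4H-1,3-dioxin-4-one F9 as a mixture of diastereomers, and Dess–Martin periodinane in CH2Cl2 would oxidise F9 to 7.

**Further compounds**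
F1 | step 4 | 7-hydroxy-2,2,5,8-tetramethyl-4H-1,3-benzodioxin-4-one | Cc1cc(O)c(C)c2OC(C)(C)OC(=O)c12
F2 | step 4 | 7-(benzyloxy)-2,2,5,8-tetramethyl-4H-1,3-benzodioxin-4-one | Cc1cc(OCc3ccccc3)c(C)c2OC(C)(C)OC(=O)c12
F3 | step 4 | 4-(benzyloxy)-2-hydroxy-3,6-dimethylbenzoic acid | Cc1cc(OCc2ccccc2)c(C)c(O)c1C(=O)O
F4 | step 4 | methyl 4-{[4-(benzyloxy)-2-hydroxy-3,6-dimethylbenzoyl]oxy}-2-hydroxy-6-methylbenzoate | COC(=O)c1c(C)cc(OC(=O)c2c(C)cc(OCc3ccccc3)c(C)c2O)cc1O
F5 | step 5 | 6-(4-chloro-3,5-dioxohexan-2-yl)-2,2-dimethyl-4H-1,3-dioxin-4-one (mixture of diastereomers, keto form drawn) | CC(=O)C(Cl)C(=O)C(C)C1=CC(=O)OC(C)(C)O1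
F6 | step 5 | 6-chloro-4-methyl-3,5,7-trioxooct-1-en-1-one (acylketene, not isolated) | CC(=O)C(Cl)C(=O)C(C)C(=O)C=C=O
F7 | step 5 | methyl 4-[(6-chloro-4-methyl-3,5,7-trioxooctanoyl)oxy]-2-hydroxy-6-methylbenzoate (not isolated) | COC(=O)c1c(C)cc(OC(=O)CC(=O)C(C)C(=O)C(Cl)C(C)=O)cc1O
F8 | step 5 | 3-hydroxy-4-(methoxycarbonyl)-5-methylphenyl 3-chloro-2-hydroxy-2,5-dimethyl-4,6-dioxocyclohexane-1-carboxylate (mixture of diastereomers, not isolated) | COC(=O)c1c(C)cc(OC(=O)C2C(=O)C(C)C(=O)C(Cl)C2(C)O)cc1O
F9 | step 3 | 6-(5-hydroxy-3-oxohexan-2-yl)-2,2-dimethyl-4H-1,3-dioxin-4-one (mixture of diastereomers) | CC(O)CC(=O)C(C)C1=CC(=O)OC(C)(C)O1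
A1 | direct plan | methyl 6-methyl-2,4-dioxocyclohexane-1-carboxylate (racemic trans) | COC(=O)[C@@H]1[C@@H](C)CC(=O)CC1=O
A2 | direct plan | 2,5-dimethylresorcinol | Cc1cc(O)c(C)c(O)c1
A3 | direct plan | 3-chloro-4,6-bis(methoxymethoxy)-2,5-dimethylbenzoic acid | OC(=O)c1c(C)c(Cl)c(OCOC)c(C)c1OCOC
A4 | direct plan | methyl 4-{[3-chloro-4,6-bis(methoxymethoxy)-2,5-dimethylbenzoyl]oxy}-6-methyl-2-oxocyclohex-3-ene-1-carboxylate (racemic trans) | COC(=O)[C@@H]1[C@@H](C)CC(OC(=O)c2c(C)c(Cl)c(OCOC)c(C)c2OCOC)=CC1=O
A5 | direct plan | methyl 4-{[3-chloro-4,6-bis(methoxymethoxy)-2,5-dimethylbenzoyl]oxy}-2-hydroxy-6-methylbenzoate | COC(=O)c1c(C)cc(OC(=O)c2c(C)c(Cl)c(OCOC)c(C)c2OCOC)cc1O
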